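**Plan** (chromanone numbering: O1, C2, C3, C4, C4a, C5–C8, C8a)

- Retrosynthesis: cut O1–C2 (oxa-Michael), then C4–C4a (Friedel–Crafts), then the benzene ring at C6–C7, C4a–C5 and C7–C8 (cyclobutenone/alkynyl ether benzannulation), and last the cyclobutenone into a ketene and ethoxyacetylene.
- Enabling feature: the fully substituted benzene ring C4a/C5/C6/C7/C8/C8a has oxygen on the alternating carbons C5, C7 and C8a, prenyl on C6 and the benzylic carbon on C8. A vinylketene (C7, C8, C8a, C4a) and an oxygenated alkyne (C5, C6) write this pattern directly, each oxygen arriving differently substituted (H, silyl, ethyl).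
- Forward: 3-phenylglutaric anhydride → hemiester → ketene → 3-ethoxycyclobutenone; prenyl bromide → siloxyalkyne; benzannulation makes the benzene ring; then C7 methylation, C4a tigloylation, C8a de-ethylation, closure of the pyranone ring, desilylation and ester cleavage.
- Stereochemistry: the benzylic centre (R) comes from alkaloid-catalysed desymmetrisation of the anhydride and is carried unchanged. C2 (S) and C3 (R), cis, come from a quinidine-catalysed oxa-Michael addition with kinetic protonation.

Key step: step 6

Assumption: the facial sense of the two alkaloid-controlled steps (1 and 10) is taken from closely related substrates; should either prove opposite, the pseudoenantiomeric alkaloid would be used ((DHQD)2AQN in step 1, quinine in step 10) with no other change.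

**Route**

Step 1
Reactants: 1 3-phenylglutaric anhydride
Product: 2 (3R)-5-methoxy-5-oxo-3-phenylpentanoic acid
Conditions: (DHQ)2AQN (hydroquinine anthraquinone-1,4-diyl diether, 20 mol%), MeOH, Et2O, −40 °C; then aq. HCl
Reagents that add atoms: methanol, CO
Why: Alkaloid-catalysed desymmetrising methanolysis of a prochiral glutaric anhydride, in which the catalyst acts as a chiral general base and delivers methanol to one of the two enantiotopic carbonyl groups, setting the benzylic centre (R) that later sits on C8.

Step 2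
Reactants: 2 (3R)-5-methoxy-5-oxo-3-phenylpentanoic acid
Product: 3 methyl (3S)-5-chloro-5-oxo-3-phenylpentanoate
Conditions: (COCl)2, DMF (cat.), CH2Cl2, 0 °C → rt
Reagents that add atoms: oxalyl chloride, ClC(=O)C(=O)Cl
Why: Acid chloride formation through the chloroiminium species from DMF and oxalyl chloride is mild enough to leave the methyl ester and the non-enolisable benzylic centre untouched (the descriptor changes by priority only).

Step 3
Reactants: 3 methyl (3S)-5-chloro-5-oxo-3-phenylpentanoate; 4 ethoxyacetylene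
Product: 6 methyl (3S)-3-(2-ethoxy-4-oxocyclobut-2-en-1-yl)-3-phenylpropanoate (both ring epimers), via ketene 5 (not isolated)
Conditions: Et3N (slow addition), Et2O, 0 °C → rt
Reagents that add atoms: none
Why: Dehydrochlorination gives the monosubstituted ketene, which is trapped in a ketene–alkoxyacetylene [2+2] cycloaddition whose polarity (ketene carbonyl carbon to the terminal alkyne carbon) puts ethoxy on C3 and the side chain on C4 of the cyclobutenone; the new ring stereocentre forms without control and is erased in step 6.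

Step 4
Reactants: 7 prenyl bromide (1-bromo-3-methylbut-2-ene); 8 ethynylmagnesium bromide
Product: 9 5-methylhex-4-en-1-yne
Conditions: CuCl (5 mol%), THF, 0 °C → rt
Reagents that add atoms: none
Why: Copper-catalysed coupling of an alkynyl Grignard reagent with an allylic bromide should take place at the unhindered primary terminus of the prenyl unit and give the skipped enyne.

Step 5
Reactants: 9 5-methylhex-4-en-1-yne
Product: 12 triisopropyl[(5-methylhex-4-en-1-yn-1-yl)oxy]silane, via lithium acetylide 10 (not isolated), via lithium ynolate 11 (not isolated)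
Conditions: n-BuLi, THF, −78 °C; t-BuOOLi (from t-BuOOH, LiN(SiMe3)2), −78 → 0 °C; i-Pr3SiOTf, −78 → 0 °C
Reagents that add atoms: tert-butyl hydroperoxide, CC(C)(C)OO; triisopropylsilyl trifluoromethanesulfonate, CC(C)[Si](C(C)C)(C(C)C)OS(=O)(=O)C(F)(F)F
Why: Oxygen transfer from the lithium peroxide to the lithium acetylide gives the ynolate, which the bulky silyl triflate traps on oxygen (siloxyalkyne synthesis by acetylide oxidation), the triisopropylsilyl group being large enough to suppress 1,3-silyl migration to a silylketene.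

Step 6
Reactants: 6 methyl (3S)-3-(2-ethoxy-4-oxocyclobut-2-en-1-yl)-3-phenylpropanoate; 12 triisopropyl[(5-methylhex-4-en-1-yn-1-yl)oxy]silane
Product: 17 methyl (3R)-3-[2-ethoxy-6-hydroxy-5-(3-methylbut-2-en-1-yl)-4-(triisopropylsilyloxy)phenyl]-3-phenylpropanoate, via vinylketene 13 (not isolated), via vinylcyclobutenone 14 (not isolated), via dienylketene 15 (not isolated), via cyclohexadienone 16 (not isolated)
Conditions: toluene (degassed), 80 → 110 °C
Reagents that add atoms: none
Why: Heating opens the cyclobutenone by 4π-electrocyclic cleavage (side chain rotating outward, which also keeps the benzylic C–H away from the ketene) to vinylketene 13, whose ketene C=C adds [2+2] to the electron-rich siloxyalkyne to give 14; a second 4π opening gives dienylketene 15, which closes to cyclohexadienone 16 and tautomerises to the phenol. This is the Danheiser benzannulation in its siloxyalkyne form, here with a 3-alkoxycyclobutenone as the less usual vinylketene source. The benzene ring is closed by a thermal 6π-disrotatory electrocyclisation that makes the C7–C8 bond, after the [2+2] step has joined C6–C7 and C4a–C5. No stereocentre is created: the ring epimers of 6 converge once C8 becomes sp2, and the benzylic centre lies outside every pericyclic array and is not acidic under neutral thermal conditions. The one selectivity needed is regiochemical, ketene carbonyl carbon to the prenyl-bearing alkyne carbon, and the polarisation of the silyl ynol ether secures it, so that C7 emerges as free OH, C5 as silyl ether and C8a as ethyl ether. Neutral conditions and prompt methylation in step 7 should limit closure of the new phenol onto the neighbouring ester.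

Step 7
Reactants: 17 methyl (3R)-3-[2-ethoxy-6-hydroxy-5-(3-methylbut-2-en-1-yl)-4-(triisopropylsilyloxy)phenyl]-3-phenylpropanoate
Product: 18 methyl (3R)-3-[2-ethoxy-6-methoxy-5-(3-methylbut-2-en-1-yl)-4-(triisopropylsilyloxy)phenyl]-3-phenylpropanoate
Conditions: MeI, K2CO3, acetone, 40 °C
Reagents that add atoms: iodomethane, CI
Why: Williamson O-methylation of the single free phenol with a weak carbonate base in an aprotic solvent should leave the aryl silyl ether and the ester intact and outrun closure of the phenoxide onto the ester, which would have to expel methoxide.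

Step 8
Reactants: 18 methyl (3R)-3-[2-ethoxy-6-methoxy-5-(3-methylbut-2-en-1-yl)-4-(triisopropylsilyloxy)phenyl]-3-phenylpropanoate; 19 tigloyl chloride ((E)-2-methylbut-2-enoyl chloride)
Product: 20 methyl (3R)-3-[2-ethoxy-6-methoxy-3-[(E)-2-methylbut-2-enoyl]-5-(3-methylbut-2-en-1-yl)-4-(triisopropylsilyloxy)phenyl]-3-phenylpropanoate
Conditions: SnCl4, 2,6-di-tert-butyl-4-methylpyridine, CH2Cl2, −78 → −40 °C
Reagents that add atoms: none
Why: Friedel–Crafts acylation at C4a, the only unsubstituted ring position and the one ortho, ortho and para to the three oxygen donors, with the hindered pyridine taking up HCl so that the prenyl double bond and the silyl ether should survive; both positions ortho to the new aryl enone are blocked, which excludes Nazarov closure.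

Step 9
Reactants: 20 methyl (3R)-3-[2-ethoxy-6-methoxy-3-[(E)-2-methylbut-2-enoyl]-5-(3-methylbut-2-en-1-yl)-4-(triisopropylsilyloxy)phenyl]-3-phenylpropanoate
Product: 22 methyl (3R)-3-[2-hydroxy-6-methoxy-3-[(E)-2-methylbut-2-enoyl]-5-(3-methylbut-2-en-1-yl)-4-(triisopropylsilyloxy)phenyl]-3-phenylpropanoate, via dichloroboryl ether 21 (not isolated)
Conditions: BCl3, CH2Cl2, −78 → −20 °C; then H2O, 0 °C
Reagents that add atoms: none
Why: Chelation-controlled ether cleavage, in which BCl3 bridges the ketone oxygen and the more Lewis-basic ethoxy oxygen at C8a and chloride removes the ethyl group, whereas the unchelated para methoxy group and the hindered, weakly basic silyloxy oxygen at C5 should be spared at low temperature.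

Step 10
Reactants: 22 methyl (3R)-3-[2-hydroxy-6-methoxy-3-[(E)-2-methylbut-2-enoyl]-5-(3-methylbut-2-en-1-yl)-4-(triisopropylsilyloxy)phenyl]-3-phenylpropanoate
Product: 23 methyl (3R)-3-[(2S,3R)-7-methoxy-2,3-dimethyl-6-(3-methylbut-2-en-1-yl)-4-oxo-5-(triisopropylsilyloxy)chroman-8-yl]-3-phenylpropanoate
Conditions: quinidine (20 mol%), chlorobenzene, rt
Reagents that add atoms: none
Why: Cinchona-alkaloid-catalysed intramolecular oxa-Michael addition (6-endo) of an o-tigloylphenol, a reaction type known to give cis-2,3-dimethylchroman-4-ones: the quinuclidine nitrogen activates the phenol while the C9 hydroxyl binds the enone, the phenoxide adds to one face of the β-carbon to set C2 (S), and the enolate is protonated opposite to the C2 methyl group, which sets C3 (R) and the cis relationship under kinetic control.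

Step 11
Reactants: 23 methyl (3R)-3-[(2S,3R)-7-methoxy-2,3-dimethyl-6-(3-methylbut-2-en-1-yl)-4-oxo-5-(triisopropylsilyloxy)chroman-8-yl]-3-phenylpropanoate
Product: 24 methyl (3R)-3-[(2S,3R)-5-hydroxy-7-methoxy-2,3-dimethyl-6-(3-methylbut-2-en-1-yl)-4-oxochroman-8-yl]-3-phenylpropanoate
Conditions: HF·pyridine, pyridine, THF, 0 °C
Reagents that add atoms: none
Why: Fluoride cleavage of the aryl silyl ether under buffered, mildly acidic conditions should free the C5 phenol, which is then held by a hydrogen bond to the C4 carbonyl, while avoiding the basic media that would epimerise C3 or reopen the pyranone ring.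

Step 12
Reactants: 24 methyl (3R)-3-[(2S,3R)-5-hydroxy-7-methoxy-2,3-dimethyl-6-(3-methylbut-2-en-1-yl)-4-oxochroman-8-yl]-3-phenylpropanoate
Product: 26 (3R)-3-[(2S,3R)-5-hydroxy-7-methoxy-2,3-dimethyl-6-(3-methylbut-2-en-1-yl)-4-oxochroman-8-yl]-3-phenylpropanoic acid, via trimethylstannyl ester 25 (not isolated)
Conditions: Me3SnOH, ClCH2CH2Cl, 70 °C; then 0.1 M aq. HCl wash
Reagents that add atoms: trimethyltin hydroxide, C[Sn](C)(C)O
Why: Trimethyltin hydroxide cleaves the methyl ester through the stannyl ester under nearly neutral conditions (tin hydroxide-mediated ester hydrolysis), chosen because alkali hydroxide would risk epimerisation at C3 and retro-oxa-Michael opening of the cis-chromanone.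

**Compound list**

1 | 3-phenylglutaric anhydride | O=C1CC(CC(=O)O1)c1ccccc1 | starting material
2 | (3R)-5-methoxy-5-oxo-3-phenylpentanoic acid | OC(=O)C[C@H](CC(=O)OC)c1ccccc1 | intermediate
3 | methyl (3S)-5-chloro-5-oxo-3-phenylpentanoate | ClC(=O)C[C@H](CC(=O)OC)c1ccccc1 | intermediate
4 | ethoxyacetylene | CCOC#C | starting material
5 | ketene methyl (3S)-5-oxo-3-phenylpent-4-enoate (not isolated) | O=C=C[C@H](CC(=O)OC)c1ccccc1 | intermediate
6 | methyl (3S)-3-(2-ethoxy-4-oxocyclobut-2-en-1-yl)-3-phenylpropanoate (both ring epimers) | O=C1C=C(OCC)C1[C@H](CC(=O)OC)c1ccccc1 | intermediate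
7 | prenyl bromide (1-bromo-3-methylbut-2-ene) | CC(C)=CCBr | starting material
8 | ethynylmagnesium bromide | C#C[Mg]Br | starting material
9 | 5-methylhex-4-en-1-yne | CC(C)=CCC#C | intermediate
10 | lithium acetylide of 5-methylhex-4-en-1-yne (not isolated) | [Li]C#CCC=C(C)C | intermediate
11 | lithium 5-methylhex-4-en-1-yn-1-olate (not isolated) | [Li]OC#CCC=C(C)C | intermediate
12 | triisopropyl[(5-methylhex-4-en-1-yn-1-yl)oxy]silane | CC(C)=CCC#CO[Si](C(C)C)(C(C)C)C(C)C | intermediate
13 | vinylketene methyl (3S,4Z)-5-ethoxy-7-oxo-3-phenylhepta-4,6-dienoate (not isolated) | O=C=C/C(OCC)=C/[C@H](CC(=O)OC)c1ccccc1 | intermediate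
14 | vinylcyclobutenone methyl (3S,4Z)-5-ethoxy-5-[3-(3-methylbut-2-en-1-yl)-4-oxo-2-(triisopropylsilyloxy)cyclobut-2-en-1-yl]-3-phenylpent-4-enoate (not isolated) | O=C1C(CC=C(C)C)=C(O[Si](C(C)C)(C(C)C)C(C)C)C1/C(OCC)=C/[C@H](CC(=O)OC)c1ccccc1 | intermediate
15 | dienylketene methyl (3S,4Z,6E)-5-ethoxy-8-(3-methylbut-2-en-1-yl)-9-oxo-3-phenyl-7-(triisopropylsilyloxy)nona-4,6,8-trienoate (not isolated) | O=C=C(CC=C(C)C)/C(O[Si](C(C)C)(C(C)C)C(C)C)=C\C(OCC)=C\[C@H](CC(=O)OC)c1ccccc1 | intermediate
16 | cyclohexadienone methyl (3S)-3-[2-ethoxy-5-(3-methylbut-2-en-1-yl)-6-oxo-4-(triisopropylsilyloxy)cyclohexa-2,4-dien-1-yl]-3-phenylpropanoate (not isolated) | O=C1C(CC=C(C)C)=C(O[Si](C(C)C)(C(C)C)C(C)C)C=C(OCC)C1[C@H](CC(=O)OC)c1ccccc1 | intermediate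
17 | methyl (3R)-3-[2-ethoxy-6-hydroxy-5-(3-methylbut-2-en-1-yl)-4-(triisopropylsilyloxy)phenyl]-3-phenylpropanoate | Oc1c(CC=C(C)C)c(O[Si](C(C)C)(C(C)C)C(C)C)cc(OCC)c1[C@H](CC(=O)OC)c1ccccc1 | intermediate
18 | methyl (3R)-3-[2-ethoxy-6-methoxy-5-(3-methylbut-2-en-1-yl)-4-(triisopropylsilyloxy)phenyl]-3-phenylpropanoate | COc1c(CC=C(C)C)c(O[Si](C(C)C)(C(C)C)C(C)C)cc(OCC)c1[C@H](CC(=O)OC)c1ccccc1 | intermediate
19 | tigloyl chloride ((E)-2-methylbut-2-enoyl chloride) | C/C=C(\C)C(Cl)=O | starting material
20 | methyl (3R)-3-[2-ethoxy-6-methoxy-3-[(E)-2-methylbut-2-enoyl]-5-(3-methylbut-2-en-1-yl)-4-(triisopropylsilyloxy)phenyl]-3-phenylpropanoate | COc1c(CC=C(C)C)c(O[Si](C(C)C)(C(C)C)C(C)C)c(C(=O)/C(C)=C/C)c(OCC)c1[C@H](CC(=O)OC)c1ccccc1 | intermediate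
21 | methyl (3R)-3-[2-(dichloroboryloxy)-6-methoxy-3-[(E)-2-methylbut-2-enoyl]-5-(3-methylbut-2-en-1-yl)-4-(triisopropylsilyloxy)phenyl]-3-phenylpropanoate (not isolated) | COc1c(CC=C(C)C)c(O[Si](C(C)C)(C(C)C)C(C)C)c(C(=O)/C(C)=C/C)c(OB(Cl)Cl)c1[C@H](CC(=O)OC)c1ccccc1 | intermediate
22 | methyl (3R)-3-[2-hydroxy-6-methoxy-3-[(E)-2-methylbut-2-enoyl]-5-(3-methylbut-2-en-1-yl)-4-(triisopropylsilyloxy)phenyl]-3-phenylpropanoate | COc1c(CC=C(C)C)c(O[Si](C(C)C)(C(C)C)C(C)C)c(C(=O)/C(C)=C/C)c(O)c1[C@H](CC(=O)OC)c1ccccc1 | intermediate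
23 | methyl (3R)-3-[(2S,3R)-7-methoxy-2,3-dimethyl-6-(3-methylbut-2-en-1-yl)-4-oxo-5-(triisopropylsilyloxy)chroman-8-yl]-3-phenylpropanoate | COc1c(CC=C(C)C)c(O[Si](C(C)C)(C(C)C)C(C)C)c2c(c1[C@H](CC(=O)OC)c1ccccc1)O[C@@H](C)[C@@H](C)C2=O | intermediate
24 | methyl (3R)-3-[(2S,3R)-5-hydroxy-7-methoxy-2,3-dimethyl-6-(3-methylbut-2-en-1-yl)-4-oxochroman-8-yl]-3-phenylpropanoate | COc1c(CC=C(C)C)c(O)c2c(c1[C@H](CC(=O)OC)c1ccccc1)O[C@@H](C)[C@@H](C)C2=O | intermediate
25 | trimethylstannyl (3R)-3-[(2S,3R)-5-hydroxy-7-methoxy-2,3-dimethyl-6-(3-methylbut-2-en-1-yl)-4-oxochroman-8-yl]-3-phenylpropanoate (not isolated) | COc1c(CC=C(C)C)c(O)c2c(c1[C@H](CC(=O)O[Sn](C)(C)C)c1ccccc1)O[C@@H](C)[C@@H](C)C2=O | intermediate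
26 | (3R)-3-[(2S,3R)-5-hydroxy-7-methoxy-2,3-dimethyl-6-(3-methylbut-2-en-1-yl)-4-oxochroman-8-yl]-3-phenylpropanoic acid (CNP0172137.1) | COc1c(CC=C(C)C)c(O)c2c(c1[C@H](CC(=O)O)c1ccccc1)O[C@@H](C)[C@@H](C)C2=O | target

**Step count**

Total: 12 steps. Longest linear sequence: 10 steps (steps 1–3 and 6–12); steps 4–5 form the alkyne branch.

**Three steps most likely to fail**

Step 8. The acylium ion may attack the doubly flanked C4a position more slowly than it acylates the prenyl double bond, or acid may cyclise the prenyl group or strip the silyl ether. The fallback sets out from 18 and gives up direct acylation. Vilsmeier–Haack formylation (POCl3, DMF), which is sterically less demanding and does not touch simple alkenes, should give the aldehyde methyl (3R)-3-[2-ethoxy-3-formyl-6-methoxy-5-(3-methylbut-2-en-1-yl)-4-(triisopropylsilyloxy)phenyl]-3-phenylpropanoate F2. Addition of the alkenyllithium made from (E)-2-bromobut-2-ene and t-BuLi at −78 °C, where the aldehyde is far more electrophilic than the ester, should give the allylic alcohol methyl (3R)-3-[2-ethoxy-3-[(E)-1-hydroxy-2-methylbut-2-en-1-yl]-6-methoxy-5-(3-methylbut-2-en-1-yl)-4-(triisopropylsilyloxy)phenyl]-3-phenylpropanoate F3 as a mixture of carbinol epimers. Oxidation with MnO2 comes back to the route at 20.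

Step 6. At the annulation temperature the new C7 phenol may close onto the neighbouring methyl ester with loss of methanol, the more so if the 3-ethoxycyclobutenone opens sluggishly and forces higher temperatures. The fallback sets out from 6 and 12 and makes this closure deliberate. The crude annulation mixture is heated with a catalytic amount of pyridinium p-toluenesulfonate in toluene so that all material converges on the lactone (4R)-5-ethoxy-8-(3-methylbut-2-en-1-yl)-4-phenyl-7-(triisopropylsilyloxy)chroman-2-one F1, which masks phenol and carboxyl at once. The lactone is then opened with one equivalent of NaOMe in THF–MeOH at −40 °C (an aryl ester should react far faster than the aryl silyl ether), and the liberated phenoxide is methylated in the same flask with MeI. This comes back to the route at 18.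

Step 10. The benzylic centre next to the reacting phenol may oppose the catalyst, giving poor facial selectivity at C2, or the kinetic cis product may drift to the trans isomer. The fallback sets out from 22 and replaces catalyst control by equilibration, separation and kinetic protonation. Catalytic 1,8-diazabicyclo[5.4.0]undec-7-ene in toluene should close the ring under thermodynamic control to the two trans-chromanones, methyl (3R)-3-[(2S,3S)-7-methoxy-2,3-dimethyl-6-(3-methylbut-2-en-1-yl)-4-oxo-5-(triisopropylsilyloxy)chroman-8-yl]-3-phenylpropanoate F4 and its (2R,3R) isomer methyl (3R)-3-[(2R,3R)-7-methoxy-2,3-dimethyl-6-(3-methylbut-2-en-1-yl)-4-oxo-5-(triisopropylsilyloxy)chroman-8-yl]-3-phenylpropanoate F5. These are diastereomers because of the benzylic centre and would be separated by chromatography; the (2R,3R) isomer is returned to the equilibration, where C2 scrambles by retro-oxa-Michael opening. The (2S,3S) isomer is converted into its lithium enolate (LiN(SiMe3)2, THF, −78 °C) and protonated with 2,6-di-tert-butylphenol from the face away from the pseudo-axial C2 methyl group. This inverts C3 and comes back to the route at 23.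

**Further compounds**

F1 | step 6 | (4R)-5-ethoxy-8-(3-methylbut-2-en-1-yl)-4-phenyl-7-(triisopropylsilyloxy)chroman-2-one | O=C1C[C@H](c2ccccc2)c2c(OCC)cc(O[Si](C(C)C)(C(C)C)C(C)C)c(CC=C(C)C)c2O1
F2 | step 8 | methyl (3R)-3-[2-ethoxy-3-formyl-6-methoxy-5-(3-methylbut-2-en-1-yl)-4-(triisopropylsilyloxy)phenyl]-3-phenylpropanoate | COc1c(CC=C(C)C)c(O[Si](C(C)C)(C(C)C)C(C)C)c(C=O)c(OCC)c1[C@H](CC(=O)OC)c1ccccc1
F3 | step 8 | methyl (3R)-3-[2-ethoxy-3-[(E)-1-hydroxy-2-methylbut-2-en-1-yl]-6-methoxy-5-(3-methylbut-2-en-1-yl)-4-(triisopropylsilyloxy)phenyl]-3-phenylpropanoate (carbinol epimers) | COc1c(CC=C(C)C)c(O[Si](C(C)C)(C(C)C)C(C)C)c(C(O)/C(C)=C/C)c(OCC)c1[C@H](CC(=O)OC)c1ccccc1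
F4 | step 10 | methyl (3R)-3-[(2S,3S)-7-methoxy-2,3-dimethyl-6-(3-methylbut-2-en-1-yl)-4-oxo-5-(triisopropylsilyloxy)chroman-8-yl]-3-phenylpropanoate | COc1c(CC=C(C)C)c(O[Si](C(C)C)(C(C)C)C(C)C)c2c(c1[C@H](CC(=O)OC)c1ccccc1)O[C@@H](C)[C@H](C)C2=O
F5 | step 10 | methyl (3R)-3-[(2R,3R)-7-methoxy-2,3-dimethyl-6-(3-methylbut-2-en-1-yl)-4-oxo-5-(triisopropylsilyloxy)chroman-8-yl]-3-phenylpropanoate | COc1c(CC=C(C)C)c(O[Si](C(C)C)(C(C)C)C(C)C)c2c(c1[C@H](CC(=O)OC)c1ccccc1)O[C@H](C)[C@@H](C)C2=O
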